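all flasks: substrate 0.10 M

| flask | coupling partner | remark | time |
|---|---|---|---|
| noon | 0.16 M | run made earlier |  |
| midnight | 0.22 M | run made earlier |  |
| dawn | 0.45 M | run made earlier |  |
| north-east | 0.150 M |  | 4.0 h |
| south-east | 0.380 M |  | 4.0 h |

| run | time / h | bis adduct / % | other mono adduct / % | substrate / % | single product / % |
|---|---|---|---|---|---|
| noon | 0.500 | 3.4 | 7.1 | 79.1 | 13.0 |
| noon | 1.33 | 11.2 | 10.8 | 60.7 | 17.6 |
| noon | 2.50 | 21.6 | 16.3 | 43.4 | 20.0 |
| noon | 4.00 | 28.3 | 17.5 | 36.4 | 20.7 |
| midnight | 0.333 | 3.4 | 5.1 | 79.9 | 11.1 |
| midnight | 0.667 | 6.6 | 11.1 | 66.8 | 16.8 |
| midnight | 1.50 | 19.4 | 13.4 | 45.1 | 21.4 |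
| midnight | 4.00 | 39.8 | 17.7 | 24.7 | 16.4 |
| dawn | 0.500 | 14.4 | 12.3 | 51.6 | 18.4 |
| dawn | 1.33 | 36.8 | 18.2 | 27.8 | 17.2 |
| dawn | 2.50 | 55.2 | 20.0 | 13.7 | 11.6 |
| dawn | 4.00 | 64.1 | 21.3 | 6.2 | 7.0 |

(readings scatter by 1 percentage point)

- what was read earlier has a scatter of 1 percentage point, one standard deviation

1. which of these there is most of at the end, counted by the substrate in it, north-east (substrate / bis adduct / other mono adduct / single product)
2. which of these there is most of at the end, counted by the substrate in it, south-east (substrate / bis adduct / other mono adduct / single product)
3. how much there is at the end of the one of these that leads, in percent of the substrate charged: north-east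
4. how much there is at the end of the one of these that leads, in percent of the substrate charged: south-east

With substrate held at 0.10 M, the amount of coupling partner is what changes from flask to flask, so the first question is what stays nearly constant at 4.0 h as that amount changes. Treated as a pseudo-first-order decay, although the partner is used up along the way, substrate carries the exponent ln(charged/left). Divided by the partner charge, this exponent reads 6.32 /M for noon, 6.36 /M for midnight and 6.18 /M for dawn. Their mean, 6.28 /M, is a reading of the depletion per molar of partner at this time.

Frozen at that value, it gives an estimate for the second question, how much substrate stands at the end: 39.0% in north-east and 9.18% in south-east.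

The third question is whether a product passes it. Noon, the nearest charge to north-east, ended with 28.3% of bis adduct, its largest product. That is less than the substrate reckoned for north-east, and north-east has less partner, so substrate should lead there. In south-east, a straight line between midnight and dawn puts bis adduct at 56.7%, far above the substrate, so bis adduct should lead.

The forecast, made to “interpolate the 4 h results against starting partner”, names substrate at 38% for north-east and bis adduct at 59% for south-east. Its substrate figure for north-east is lower than this reckoning's, and its bis adduct figure for south-east is higher.

The flask gives substrate at 37.6% in north-east and bis adduct at 59.9% in south-east.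

    coupling partner + other mono adduct → bis adduct (k = 0.480 /M/h)
    substrate + coupling partner → other mono adduct (k = 0.930 /M/h)
    substrate + coupling partner → single product (k = 2.30 /M/h)
    2 coupling partner → self-condensation product (k = 0.460 /M/h)
    coupling partner + single product → bis adduct (k = 5.10 /M/h)

South-east holds 0.0672 M of self-condensation product at 4.00 h, more than the 0.0123 M in north-east, while free coupling partner stands at 25% of its charge in north-east and 25% in south-east. Against the frozen 6.28 /M, the depletion per molar of partner comes to 6.52 /M in north-east and 6.00 /M in south-east.

Readings and results are simulated for substances that don't exist, noise included.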